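**Strategy.** The route rests on cutting the saturated C1'–C2' bond of the side chain (chain carbons numbered C1'–C19' outward from ring carbon C2 of the dihydropyranone). C2'–C19' is then an intact oleyl unit, while C1', C2, C3 and C4 are four of the five carbons of an O-silylated (R)-3-hydroxyglutaric half-ester. A mixed Kolbe electrolysis of (Z)-nonadec-10-enoic acid with that half-ester strips one CO2 from each partner and joins the two primary radicals in a single operation, delivering the complete C22 chain with the C2 stereocentre and the Z-alkene already in place. The six-membered ring (O1–C6) is closed last from a propynyl ketone.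

Key step: step 2

Assumption: the (3R)-half-ester 4 is bought enantiopure (it is a bulk statin side-chain intermediate), so the single stereocentre of the target, C2 (R), arrives with this building block; oleyl bromide 1 is taken in a grade of high Z-purity.

**Step 1**
Reactants: 1 oleyl bromide [(Z)-1-bromooctadec-9-ene]
Product: 3 (Z)-nonadec-10-enoic acid, via oleylmagnesium bromide 2 (not isolated)
Conditions: Mg, THF, 40 °C; then CO2 (gas), −20 °C to rt; 1 M aq. HCl
Reagents that add atoms: carbon dioxide, O=C=O
Why: Grignard formation followed by carboxylation is a standard one-carbon homologation of a primary bromide, and the isolated Z-alkene is inert to magnesium and CO2 while no stereocentre is involved.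

**Step 2**
Reactants: 3 (Z)-nonadec-10-enoic acid (fourfold excess); 4 (3R)-3-[(tert-butyldimethylsilyl)oxy]-5-methoxy-5-oxopentanoic acid
Product: 5 methyl (3R,13Z)-3-[(tert-butyldimethylsilyl)oxy]docos-13-enoate
Conditions: Pt-foil anode, Pt cathode, undivided cell, MeOH, NaOMe (ca. 10 mol% neutralisation), ca. 0.2 A cm−2, 40 °C; chromatography
Reagents that add atoms: none
Why: In this mixed Kolbe electrolysis each carboxylate is oxidised by one electron at smooth platinum, loses CO2, and the oleyl radical and the primary CH2 radical next to the silyloxy-bearing carbon combine in the dense radical layer at the electrode to make C1'–C2'. The closest known reaction type is the mixed Kolbe coupling of Z-unsaturated fatty acids with half-esters, and of O-protected chiral 3-hydroxy acids for chain extension. No ring is closed and no stereocentre is created; the future C2 centre is carried through unchanged because the radical sits on the neighbouring CH2, not on the carbinol carbon. The step needs cross- over homo-coupling, which the excess of the inexpensive acid 3 should secure statistically with respect to 4, the non-polar C36 diene and the polar diester dimer being removed by chromatography. It also needs radical pairing over further oxidation to cations, which two primary radicals (one inductively deactivated by the adjacent oxygen), platinum, high current density and a low degree of neutralisation all favour. The alkene at C9/C10 of the oleyl radical is out of reach for cyclisation and should keep its Z geometry, the methyl ester is degenerate towards the solvent, and the secondary silyl ether should tolerate the weakly acidic electrolyte.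

**Step 3**
Reactants: 5 methyl (3R,13Z)-3-[(tert-butyldimethylsilyl)oxy]docos-13-enoate
Product: 6 (3R,13Z)-3-[(tert-butyldimethylsilyl)oxy]-N-methoxy-N-methyldocos-13-enamide
Conditions: MeNHOMe·HCl, i-PrMgCl, THF, −20 to 0 °C; aq. NH4Cl
Reagents that add atoms: N,O-dimethylhydroxylamine hydrochloride, CNOC.Cl
Why: Weinreb amide synthesis by aminolysis of the methyl ester with the chloromagnesium amide of N,O-dimethylhydroxylamine runs at low temperature, where the silyl ether and alkene are untouched and the C3 stereocentre, which carries no acidic hydrogen, cannot epimerise.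

**Step 4**
Reactants: 6 (3R,13Z)-3-[(tert-butyldimethylsilyl)oxy]-N-methoxy-N-methyldocos-13-enamide; 7 1-propynylmagnesium bromide
Product: 8 (6R,16Z)-6-[(tert-butyldimethylsilyl)oxy]pentacos-16-en-2-yn-4-one
Conditions: THF, −20 to 0 °C; inverse quench into cold 1 M aq. HCl
Reagents that add atoms: none
Why: In this Weinreb ketone synthesis the alkynyl Grignard adds once to give a magnesium-chelated tetrahedral intermediate that collapses to the ynone only on the acidic quench, which also protonates the released amine so that it cannot add to the ynone.

**Step 5**
Reactants: 8 (6R,16Z)-6-[(tert-butyldimethylsilyl)oxy]pentacos-16-en-2-yn-4-one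
Product: 10 (2R)-6-methyl-2-[(10Z)-nonadec-10-en-1-yl]-2,3-dihydro-4H-pyran-4-one, via (6R,16Z)-6-hydroxypentacos-16-en-2-yn-4-one 9 (not isolated)
Conditions: TsOH·H2O, MeOH, 0 °C to rt
Reagents that add atoms: none
Why: Acidic methanolysis removes the silyl ether and the freed hydroxyl adds to the acid-activated ynone at its methyl-bearing carbon in a 6-endo-dig oxa-Michael closure of O1–C6 to give the vinylogous ester, with C2 not involved and any methanol adduct of the ynone converging on the same ring by addition–elimination.

**Compound list**
1 | oleyl bromide, (Z)-1-bromooctadec-9-ene | CCCCCCCC/C=C\CCCCCCCCBr | starting material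
2 | oleylmagnesium bromide, (Z)-octadec-9-en-1-ylmagnesium bromide | CCCCCCCC/C=C\CCCCCCCC[Mg]Br | intermediate
3 | (Z)-nonadec-10-enoic acid | CCCCCCCC/C=C\CCCCCCCCC(=O)O | intermediate
4 | (3R)-3-[(tert-butyldimethylsilyl)oxy]-5-methoxy-5-oxopentanoic acid | OC(=O)C[C@@H](O[Si](C)(C)C(C)(C)C)CC(=O)OC | starting material
5 | methyl (3R,13Z)-3-[(tert-butyldimethylsilyl)oxy]docos-13-enoate | CCCCCCCC/C=C\CCCCCCCCC[C@@H](O[Si](C)(C)C(C)(C)C)CC(=O)OC | intermediate
6 | (3R,13Z)-3-[(tert-butyldimethylsilyl)oxy]-N-methoxy-N-methyldocos-13-enamide | CCCCCCCC/C=C\CCCCCCCCC[C@@H](O[Si](C)(C)C(C)(C)C)CC(=O)N(C)OC | intermediate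
7 | 1-propynylmagnesium bromide | CC#C[Mg]Br | starting material
8 | (6R,16Z)-6-[(tert-butyldimethylsilyl)oxy]pentacos-16-en-2-yn-4-one | CCCCCCCC/C=C\CCCCCCCCC[C@@H](O[Si](C)(C)C(C)(C)C)CC(=O)C#CC | intermediate
9 | (6R,16Z)-6-hydroxypentacos-16-en-2-yn-4-one | CCCCCCCC/C=C\CCCCCCCCC[C@@H](O)CC(=O)C#CC | intermediate
10 | (2R)-6-methyl-2-[(10Z)-nonadec-10-en-1-yl]-2,3-dihydro-4H-pyran-4-one | CCCCCCCC/C=C\CCCCCCCCC[C@@H]1CC(=O)C=C(C)O1 | target

**Total step count:** 5
**Longest linear sequence:** 5 steps (1 → 3 → 5 → 6 → 8 → 10)

**Steps most likely to fail**

1. Step 2. The two radicals may pair mainly with their own kind, or the anode may over-oxidise them to cations or become coated with insoluble hydrocarbon, so that little cross-coupled chain forms; slow methanolysis of the silyl ether in the electrolyte would add to the loss. The fallback avoids electrolysis and sets out from oleyl bromide 1. Alkylation of the dianion of methyl acetoacetate (NaH, then n-BuLi, THF, 0 °C) at its terminal carbon should give methyl (13Z)-3-oxodocos-13-enoate F1. Hydrogenation of the ketone with RuCl2[(R)-BINAP] (H2, MeOH), which should leave the isolated alkene alone and set the (R) carbinol by catalyst control, should give methyl (3R,13Z)-3-hydroxydocos-13-enoate F2. Silylation with TBSCl and imidazole in DMF comes back to the route at 5.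

2. Step 5. After loss of the silyl group the ring closure may stall, methanol or water may add to the ynone and divert material, or prolonged acid may reopen the ring by β-elimination and erode the C2 configuration. The fallback sets out from Weinreb amide 6 and replaces the ynone by a diketone. Acylation of the lithium enolate of acetone (LDA, acetone, THF, −78 °C, excess enolate) should give (6R,16Z)-6-[(tert-butyldimethylsilyl)oxy]pentacos-16-ene-2,4-dione F3. Brief treatment with TsOH·H2O in MeOH should remove the silyl group, after which the δ-hydroxy-β-diketone should close by hemiketalisation at the acetyl carbonyl and dehydrate, arriving directly at target 10.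

3. Step 3. The basic magnesium reagents may deprotonate C2 of the ester and expel the silyloxy group (E1cB), giving a conjugated enoate or enamide instead of the amide. The fallback sets out from ester 5 and bypasses 6 by a redox sequence. Reduction with i-Bu2AlH (CH2Cl2, −78 °C) should give (3R,13Z)-3-[(tert-butyldimethylsilyl)oxy]docos-13-enal F4. Addition of 7 (THF, −78 °C) should give (6R,16Z)-6-[(tert-butyldimethylsilyl)oxy]pentacos-16-en-2-yn-4-ol F5 as both C4 epimers, which is of no consequence. Oxidation with Dess–Martin periodinane (CH2Cl2, NaHCO3) comes back to the route at ynone 8.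

**Further compounds**
F1 | step 2 | methyl (13Z)-3-oxodocos-13-enoate | CCCCCCCC/C=C\CCCCCCCCCC(=O)CC(=O)OC
F2 | step 2 | methyl (3R,13Z)-3-hydroxydocos-13-enoate | CCCCCCCC/C=C\CCCCCCCCC[C@@H](O)CC(=O)OC
F3 | step 5 | (6R,16Z)-6-[(tert-butyldimethylsilyl)oxy]pentacos-16-ene-2,4-dione | CCCCCCCC/C=C\CCCCCCCCC[C@@H](O[Si](C)(C)C(C)(C)C)CC(=O)CC(C)=O
F4 | step 3 | (3R,13Z)-3-[(tert-butyldimethylsilyl)oxy]docos-13-enal | CCCCCCCC/C=C\CCCCCCCCC[C@@H](O[Si](C)(C)C(C)(C)C)CC=O
F5 | step 3 | (6R,16Z)-6-[(tert-butyldimethylsilyl)oxy]pentacos-16-en-2-yn-4-ol (both C4 epimers) | CCCCCCCC/C=C\CCCCCCCCC[C@@H](O[Si](C)(C)C(C)(C)C)CC(O)C#CC
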